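The route rests on cutting the C6–C7 bond of the nonenoate chain, two carbons from the acyl ketone. The methyl group on C6 is read as a reduced formyl group: its carbon and the ketone carbon on C3 of the dihydropyranone ring are then 1,5-related, so C6 is the α-carbon of an aldehyde and C7 the terminal carbon of a vinyl ketone. An amine-catalysed Michael addition joins dienoate aldehyde 9 to acryloyl pyranone 21, forms C6–C7 and sets the C6 configuration in one operation. The precursor of C6 is therefore a CH2 next to a formyl group, which is reduced to methyl afterwards via its tosylhydrazone.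

Key step: step 11

Remark: locants C1 to C9 are those of the nonenoic acid chain of the target (C1 = carboxyl carbon); all 3-acyl pyranones are written as the ring 4-enol tautomer of the target structure, although they are chelated tricarbonyl tautomer mixtures.

Step 1
Reactants: 1 (2S)-2-methylbutan-1-ol
Product: 2 (2S)-2-methylbutanal
Conditions: TEMPO (1 mol%), KBr (10 mol%), NaOCl (1.1 equiv), NaHCO3 buffer, CH2Cl2/H2O, 0 °C; dried CH2Cl2 solution used directly
Reagents that add atoms: none
Why: Nitroxyl-catalysed (oxoammonium) oxidation of a primary alcohol, which at 0 °C and mildly basic pH should stop at the aldehyde without epimerising the α-stereocentre taken from the chiral pool.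

Step 2
Reactants: 2 (2S)-2-methylbutanal; 3 tert-butyl (triphenylphosphoranylidene)acetate
Product: 5 tert-butyl (2Z,4S)-2-bromo-4-methylhex-2-enoate, via bromo ylide 4 (not isolated)
Conditions: NBS (1.05 equiv), CH2Cl2, −20 °C; then K2CO3 (1.5 equiv), 2 in CH2Cl2, −20 °C to rt
Reagents that add atoms: N-bromosuccinimide, O=C1CCC(=O)N1Br
Why: Wittig olefination with a stabilised α-bromo ylide made in the flask by bromination of 3; the ester should end up trans to the alkyl group, giving the (Z)-bromo enoate, and the stereocentre of 2 is carried through.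

Step 3
Reactants: 6 pent-4-yn-1-ol
Product: 7 (4E)-5-(4,4,5,5-tetramethyl-1,3,2-dioxaborolan-2-yl)pent-4-en-1-ol
Conditions: CuCl (5 mol%), Xantphos (5 mol%), NaOtBu (10 mol%), B2pin2 (1.1 equiv), MeOH (2 equiv), THF, rt
Reagents that add atoms: bis(pinacolato)diboron, CC1(C)OB(OC1(C)C)B1OC(C)(C)C(C)(C)O1
Why: Copper-catalysed protoboration (formal hydroboration) of a terminal alkyne: syn addition of the boryl copper species with boron on the terminal carbon, then protonolysis by methanol, should give the (E)-alkenylboronate and tolerate the free hydroxyl.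

Step 4
Reactants: 5 tert-butyl (2Z,4S)-2-bromo-4-methylhex-2-enoate; 7 (4E)-5-(4,4,5,5-tetramethyl-1,3,2-dioxaborolan-2-yl)pent-4-en-1-ol
Product: 8 tert-butyl (2E,3E)-7-hydroxy-2-[(2S)-2-methylbutylidene]hept-3-enoate
Conditions: PdCl2(dppf) (5 mol%), K3PO4 (3 equiv), THF/H2O, 50 °C
Reagents that add atoms: none
Why: Suzuki–Miyaura coupling of an alkenyl bromide and an alkenylboronate, both with retention of alkene geometry, so the (2Z)-bromide becomes the (2E)-alkylidene ester and the (3E) alkene comes from 7.

Step 5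
Reactants: 8 tert-butyl (2E,3E)-7-hydroxy-2-[(2S)-2-methylbutylidene]hept-3-enoate
Product: 9 tert-butyl (2E,3E)-2-[(2S)-2-methylbutylidene]-7-oxohept-3-enoate
Conditions: TEMPO (10 mol%), PhI(OAc)2 (1.1 equiv), CH2Cl2, rt
Reagents that add atoms: none
Why: Nitroxyl-catalysed oxidation of the primary alcohol to the aldehyde, a method that should leave the diene ester and the allylic stereocentre alone.

Step 6
Reactants: 10 benzeneselenol; 11 acrylic acid
Product: 12 3-(phenylselanyl)propanoic acid
Conditions: Et3N (5 mol%), EtOH, rt, under N2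
Reagents that add atoms: none
Why: Conjugate (seleno-Michael) addition of the soft selenol to the acrylic acid β-carbon, an addition without by-product.

Step 7
Reactants: 13 ethyl (3R)-3-hydroxybutanoate; 14 tert-butyl acetate
Product: 16 tert-butyl (5R)-5-hydroxy-3-oxohexanoate, via lithium enolate 15 (not isolated)
Conditions: LiN(iPr)2 (3.6 equiv), 14 (3.6 equiv), THF, −78 °C; then 13, −78 to −30 °C; AcOH quench
Reagents that add atoms: none
Why: Crossed Claisen condensation in which excess ester enolate first deprotonates the hydroxyl and then acylates at the ethyl ester, the product being protected as its enolate; the stereocentre comes from the chiral pool and is not touched.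

Step 8
Reactants: 16 tert-butyl (5R)-5-hydroxy-3-oxohexanoate
Product: 17 (6R)-4-hydroxy-6-methyl-5,6-dihydro-2H-pyran-2-one
Conditions: TFA, CH2Cl2, rt
Reagents that add atoms: none
Why: Acidolysis of the tert-butyl ester followed by lactonisation of the δ-hydroxy β-keto acid; no bond to the stereocentre is broken, so C6 of the ring stays (R).

Step 9
Reactants: 17 (6R)-4-hydroxy-6-methyl-5,6-dihydro-2H-pyran-2-one; 12 3-(phenylselanyl)propanoic acid
Product: 19 (6R)-4-hydroxy-6-methyl-3-[3-(phenylselanyl)propanoyl]-5,6-dihydro-2H-pyran-2-one, via enol ester 18 (not isolated)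
Conditions: DCC (1.1 equiv), DMAP (0.3 equiv), CH2Cl2, 0 °C to rt
Reagents that add atoms: none
Why: Carbodiimide esterification of the ring enol followed by the DMAP-mediated O-to-C acyl shift (Fries-type rearrangement through an acylpyridinium enolate ion pair), the usual one-pot C3 acylation of 4-hydroxy pyranones.

Step 10
Reactants: 19 (6R)-4-hydroxy-6-methyl-3-[3-(phenylselanyl)propanoyl]-5,6-dihydro-2H-pyran-2-one
Product: 21 (6R)-4-hydroxy-6-methyl-3-(prop-2-enoyl)-5,6-dihydro-2H-pyran-2-one, via selenoxide 20 (not isolated)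
Conditions: 30% H2O2 (2.5 equiv), CH2Cl2, 0 °C to rt; cold water wash, solution used at once
Reagents that add atoms: none
Why: Selenide oxidation and selenoxide syn-elimination; the only hydrogens β to selenium are those α to the ketone, so the terminal enone should form below room temperature without base.

Step 11
Reactants: 9 tert-butyl (2E,3E)-2-[(2S)-2-methylbutylidene]-7-oxohept-3-enoate; 21 (6R)-4-hydroxy-6-methyl-3-(prop-2-enoyl)-5,6-dihydro-2H-pyran-2-one
Product: 24 tert-butyl (2E,3E,6R)-9-[(6R)-4-hydroxy-6-methyl-2-oxo-5,6-dihydro-2H-pyran-3-yl]-2-[(2S)-2-methylbutylidene]-6-{(E)-[2-(4-methylbenzenesulfonyl)hydrazinylidene]methyl}-9-oxonon-3-enoate, via pyrrolidine enamine 22 (not isolated), via formyl ketone 23 (not isolated)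
Conditions: 21 (1.2 equiv), (R)-2-[methoxy(diphenyl)methyl]pyrrolidine (10 mol%), CHCl3, 4 °C; then TsNHNH2 (1.1 equiv), MeOH, 0 °C
Reagents that add atoms: 4-methylbenzenesulfonohydrazide, Cc1ccc(cc1)S(=O)(=O)NN
Why: The secondary amine condenses with aldehyde 9 to the (E)-enamine 22, whose C6 adds to the unsubstituted terminal carbon (C7) of the acryloyl ketone of 21, which is activated by the internal hydrogen bond of the chelated ring enol, and hydrolysis of the iminium ion releases formyl ketone 23 and the catalyst. The closest known reaction type is the diarylprolinol ether-catalysed Michael addition of aldehydes to vinyl ketones. No ring is closed. The new stereocentre C6 is controlled by the catalyst: the methoxydiphenylmethyl group shields one face of the s-trans enamine, so the (R)-catalyst should give (6R), the descriptor that is kept when formyl later becomes methyl. The step needs chemoselectivity for the vinyl ketone over the cross-conjugated dienoate and mono-addition only; the terminal, doubly activated CH2 of 21 against the β-substituted, α-branched tert-butyl dienoate secures the first and the α-branching of 23 the second. Tosylhydrazide is added to the cold mixture because the α-branched 1,5-keto aldehyde could epimerise or cyclise on isolation.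

Step 12
Reactants: 24 tosylhydrazone of formyl ketone 23
Product: 26 tert-butyl (2E,3E,6R)-9-[(6R)-4-hydroxy-6-methyl-2-oxo-5,6-dihydro-2H-pyran-3-yl]-6-methyl-2-[(2S)-2-methylbutylidene]-9-oxonon-3-enoate, via boryl hydrazine 25 (not isolated)
Conditions: catecholborane (3 equiv), CHCl3, 0 °C; then NaOAc·3H2O, 60 °C
Reagents that add atoms: none
Why: Tosylhydrazone reduction (a mild Wolff–Kishner-type deoxygenation): hydride adds to C=N, acetate-induced loss of sulfinate gives the alkyldiazene, which loses N2 with hydrogen transfer to carbon, and C6 is not involved and keeps its configuration.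

Step 13
Reactants: 26 tert-butyl ester of the target
Product: 27 (2E,3E,6R)-9-[(6R)-4-hydroxy-6-methyl-2-oxo-5,6-dihydro-2H-pyran-3-yl]-6-methyl-2-[(2S)-2-methylbutylidene]-9-oxonon-3-enoic acid
Conditions: TFA/CH2Cl2 (1:4), 0 °C to rt
Reagents that add atoms: none
Why: Acidolysis of the tert-butyl ester through the tert-butyl cation, conditions under which the chelated tricarbonyl, the diene acid and the three stereocentres should be inert.

Compound list
1 | (2S)-2-methylbutan-1-ol | CC[C@H](C)CO | starting material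
2 | (2S)-2-methylbutanal | CC[C@H](C)C=O | intermediate
3 | tert-butyl (triphenylphosphoranylidene)acetate | CC(C)(C)OC(=O)C=P(c1ccccc1)(c1ccccc1)c1ccccc1 | starting material
4 | tert-butyl bromo(triphenylphosphoranylidene)acetate | CC(C)(C)OC(=O)C(Br)=P(c1ccccc1)(c1ccccc1)c1ccccc1 | intermediate
5 | tert-butyl (2Z,4S)-2-bromo-4-methylhex-2-enoate | CC[C@H](C)/C=C(\Br)C(=O)OC(C)(C)C | intermediate
6 | pent-4-yn-1-ol | C#CCCCO | starting material
7 | (4E)-5-(4,4,5,5-tetramethyl-1,3,2-dioxaborolan-2-yl)pent-4-en-1-ol | OCCC/C=C/B1OC(C)(C)C(C)(C)O1 | intermediate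
8 | tert-butyl (2E,3E)-7-hydroxy-2-[(2S)-2-methylbutylidene]hept-3-enoate | CC[C@H](C)/C=C(\C=C\CCCO)C(=O)OC(C)(C)C | intermediate
9 | tert-butyl (2E,3E)-2-[(2S)-2-methylbutylidene]-7-oxohept-3-enoate | CC[C@H](C)/C=C(\C=C\CCC=O)C(=O)OC(C)(C)C | intermediate
10 | benzeneselenol | [SeH]c1ccccc1 | starting material
11 | acrylic acid | C=CC(=O)O | starting material
12 | 3-(phenylselanyl)propanoic acid | OC(=O)CC[Se]c1ccccc1 | intermediate
13 | ethyl (3R)-3-hydroxybutanoate | CCOC(=O)C[C@@H](C)O | starting material
14 | tert-butyl acetate | CC(=O)OC(C)(C)C | starting material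
15 | lithium enolate of tert-butyl acetate (lithium 1-tert-butoxyethenolate) | [Li+].[O-]C(=C)OC(C)(C)C | intermediate
16 | tert-butyl (5R)-5-hydroxy-3-oxohexanoate | C[C@@H](O)CC(=O)CC(=O)OC(C)(C)C | intermediate
17 | (6R)-4-hydroxy-6-methyl-5,6-dihydro-2H-pyran-2-one | O=C1C=C(O)C[C@@H](C)O1 | intermediate
18 | (6R)-6-methyl-2-oxo-5,6-dihydro-2H-pyran-4-yl 3-(phenylselanyl)propanoate | O=C1C=C(OC(=O)CC[Se]c2ccccc2)C[C@@H](C)O1 | intermediate
19 | (6R)-4-hydroxy-6-methyl-3-[3-(phenylselanyl)propanoyl]-5,6-dihydro-2H-pyran-2-one | O=C(CC[Se]c1ccccc1)C1=C(O)C[C@@H](C)OC1=O | intermediate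
20 | (6R)-4-hydroxy-6-methyl-3-[3-(phenylseleninyl)propanoyl]-5,6-dihydro-2H-pyran-2-one (both configurations at selenium) | O=C(CC[Se](=O)c1ccccc1)C1=C(O)C[C@@H](C)OC1=O | intermediate
21 | (6R)-4-hydroxy-6-methyl-3-(prop-2-enoyl)-5,6-dihydro-2H-pyran-2-one | C=CC(=O)C1=C(O)C[C@@H](C)OC1=O | intermediate
22 | tert-butyl (2E,3E,6E)-7-{(2R)-2-[methoxy(diphenyl)methyl]pyrrolidin-1-yl}-2-[(2S)-2-methylbutylidene]hepta-3,6-dienoate | CC[C@H](C)/C=C(\C=C\C/C=C/N1CCC[C@@H]1C(OC)(c1ccccc1)c1ccccc1)C(=O)OC(C)(C)C | intermediate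
23 | tert-butyl (2E,3E,6R)-6-formyl-9-[(6R)-4-hydroxy-6-methyl-2-oxo-5,6-dihydro-2H-pyran-3-yl]-2-[(2S)-2-methylbutylidene]-9-oxonon-3-enoate | CC[C@H](C)/C=C(\C=C\C[C@H](C=O)CCC(=O)C1=C(O)C[C@@H](C)OC1=O)C(=O)OC(C)(C)C | intermediate
24 | (E)-N-tosylhydrazone of 23 | CC[C@H](C)/C=C(\C=C\C[C@H](/C=N/NS(=O)(=O)c1ccc(C)cc1)CCC(=O)C1=C(O)C[C@@H](C)OC1=O)C(=O)OC(C)(C)C | intermediate
25 | N-(1,3,2-benzodioxaborol-2-yl)-N'-tosylhydrazine from 24, boron on the nitrogen that carries the C6 methylene (ring enol shown free) | CC[C@H](C)/C=C(\C=C\C[C@H](CN(B1Oc2ccccc2O1)NS(=O)(=O)c1ccc(C)cc1)CCC(=O)C1=C(O)C[C@@H](C)OC1=O)C(=O)OC(C)(C)C | intermediate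
26 | tert-butyl (2E,3E,6R)-9-[(6R)-4-hydroxy-6-methyl-2-oxo-5,6-dihydro-2H-pyran-3-yl]-6-methyl-2-[(2S)-2-methylbutylidene]-9-oxonon-3-enoate | CC[C@H](C)/C=C(\C=C\C[C@H](C)CCC(=O)C1=C(O)C[C@@H](C)OC1=O)C(=O)OC(C)(C)C | intermediate
27 | (2E,3E,6R)-9-[(6R)-4-hydroxy-6-methyl-2-oxo-5,6-dihydro-2H-pyran-3-yl]-6-methyl-2-[(2S)-2-methylbutylidene]-9-oxonon-3-enoic acid | CC[C@H](C)/C=C(\C=C\C[C@H](C)CCC(=O)C1=C(O)C[C@@H](C)OC1=O)C(=O)O | target

Total step count: 13. Longest linear sequence: 7 steps (1, 2, 4, 5, 11, 12, 13; the pyranone branch 7, 8, 9, 10, 11, 12, 13 is equally long).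

Steps most likely to fail

Step 11. The acidic ring enol of 21 may protonate and arrest the amine catalyst, 21 may consume itself before the enamine reaches it, or an uncatalysed background addition may erode facial selectivity. The fallback keeps the same reaction type but uses a neutral acrylate surrogate and attaches the pyranone ring last. It sets out from 9: with 4-hydroxy-4-methylpent-1-en-3-one F1 and the catalyst of step 11 the formyl ketol F2 should form and is trapped as tosylhydrazone F3; catecholborane and NaOAc·3H2O reduce this to the methyl-branched ketol F4; NaIO4 in MeOH/H2O cleaves the α-hydroxy ketone to carboxylic acid F5; DCC/DMAP C-acylation of pyranone 17 with F5, as in step 9, comes back to the route at 26.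

Step 10. The vinyl ketone may close by attack of its own enol oxygen on the enone, or polymerise during oxidation and concentration. The fallback caps the enol before use. It sets out from the cold CH2Cl2 solution of 21: BF3·OEt2 at 0 °C should give the difluoroboron chelate F6, an acceptor without a free enol oxygen and without an acidic proton; its Michael addition to 9 under the conditions of step 11 should give the chelated Michael aldehyde F7, from which aqueous NaOAc in MeOH removes boron, and the route is rejoined at 23, trapped at once as 24.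

Step 12. Hydride may be delivered to the chelated acyl carbonyl, the diene may be hydroborated, or C6 may epimerise through ene-hydrazine tautomerisation. The fallback takes the methyl-bearing centre from the chiral pool, so no reduction is needed. It sets out from 5 and 17: (R)-citronellal F8 is homologated to alkyne F9 (Seyferth–Gilbert homologation with dimethyl (1-diazo-2-oxopropyl)phosphonate, K2CO3, MeOH), protoborated as in step 3 to alkenylboronate F10 and coupled with 5 as in step 4 to triene ester F11; mCPBA should epoxidise only the electron-rich trisubstituted alkene to epoxide F12, H5IO6 cleaves it to aldehyde F13, and NaClO2/NaH2PO4/2-methylbut-2-ene oxidation gives the acid F5 of the first fallback, whose DCC/DMAP C-acylation of 17 comes back to the route at 26.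

Further compounds
F1 | step 11 | 4-hydroxy-4-methylpent-1-en-3-one | C=CC(=O)C(C)(C)O
F2 | step 11 | tert-butyl (2E,3E,6R)-6-formyl-10-hydroxy-10-methyl-2-[(2S)-2-methylbutylidene]-9-oxoundec-3-enoate | CC[C@H](C)/C=C(\C=C\C[C@H](C=O)CCC(=O)C(C)(C)O)C(=O)OC(C)(C)C
F3 | step 11 | (E)-N-tosylhydrazone of F2 | CC[C@H](C)/C=C(\C=C\C[C@H](/C=N/NS(=O)(=O)c1ccc(C)cc1)CCC(=O)C(C)(C)O)C(=O)OC(C)(C)C
F4 | step 11 | tert-butyl (2E,3E,6R)-10-hydroxy-6,10-dimethyl-2-[(2S)-2-methylbutylidene]-9-oxoundec-3-enoate | CC[C@H](C)/C=C(\C=C\C[C@H](C)CCC(=O)C(C)(C)O)C(=O)OC(C)(C)C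
F5 | step 11 | (4R,6E,8E,10S)-8-(tert-butoxycarbonyl)-4,10-dimethyldodeca-6,8-dienoic acid | CC[C@H](C)/C=C(\C=C\C[C@H](C)CCC(=O)O)C(=O)OC(C)(C)C
F6 | step 10 | difluoroboron chelate of 21 (boron bridging the ring C4 oxygen and the acryloyl carbonyl oxygen) | C=CC1=[O+][B-](F)(F)OC2=C1C(=O)O[C@H](C)C2
F7 | step 10 | difluoroboron chelate of formyl ketone 23 | CC[C@H](C)/C=C(\C=C\C[C@H](C=O)CCC1=[O+][B-](F)(F)OC2=C1C(=O)O[C@H](C)C2)C(=O)OC(C)(C)C
F8 | step 12 | (3R)-3,7-dimethyloct-6-enal, (R)-citronellal | O=CC[C@H](C)CCC=C(C)C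
F9 | step 12 | (4R)-4,8-dimethylnon-7-en-1-yne | C#CC[C@H](C)CCC=C(C)C
F10 | step 12 | 2-[(1E,4R)-4,8-dimethylnona-1,7-dien-1-yl]-4,4,5,5-tetramethyl-1,3,2-dioxaborolane | CC1(C)OB(/C=C/C[C@H](C)CCC=C(C)C)OC1(C)C
F11 | step 12 | tert-butyl (2E,3E,6R)-6,10-dimethyl-2-[(2S)-2-methylbutylidene]undeca-3,9-dienoate | CC[C@H](C)/C=C(\C=C\C[C@H](C)CCC=C(C)C)C(=O)OC(C)(C)C
F12 | step 12 | tert-butyl (2E,3E,6R)-8-(3,3-dimethyloxiran-2-yl)-6-methyl-2-[(2S)-2-methylbutylidene]oct-3-enoate (both configurations at the oxirane carbon) | CC[C@H](C)/C=C(\C=C\C[C@H](C)CCC1OC1(C)C)C(=O)OC(C)(C)C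
F13 | step 12 | tert-butyl (2E,3E,6R)-6-methyl-2-[(2S)-2-methylbutylidene]-9-oxonon-3-enoate | CC[C@H](C)/C=C(\C=C\C[C@H](C)CCC=O)C(=O)OC(C)(C)C
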